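The easy step first: a first-order path gives the same percentage curve at any charge, and green, with about twice the charge of red, nearly repeats red, with 21.4% against 21.7% at 4.00 min.

| flask | starting material | remark | time |
|---|---|---|---|
| red | 0.13 M | run made earlier |  |
| green | 0.28 M | run made earlier |  |
| west | 0.15 M |  | 20 min |
| south-west | 0.25 M |  | 20 min |
| south-east | 0.40 M |  | 20 min |

| run | time / min | target / % |
|---|---|---|
| red | 1.00 | 7.2 |
| red | 1.50 | 11.2 |
| red | 2.50 | 15.8 |
| red | 4.00 | 21.7 |
| red | 6.00 | 27.2 |
| red | 10.0 | 34.2 |
| red | 15.0 | 38.7 |
| green | 0.833 | 5.7 |
| green | 2.00 | 14.0 |
| green | 4.00 | 21.4 |
| green | 6.00 | 26.9 |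
| green | 8.00 | 30.3 |
| green | 12.0 | 35.1 |
| green | 15.0 | 37.3 |

(standard deviation of a reading: 0.5 percentage points)

* [target] at the end for west, south-west, south-east, in this order
* the course of these numbers from the first flask to the last (falls all the way / rises, then falls / hardly changes / rises all the way / falls, then rises)

- in percentages every species weighs as the starting material in it: one side product C counts as two
- steps that have been proposed: starting material <-> intermediate B; starting material + intermediate A -> side product C; starting material -> intermediate A; target -> over-reaction product; intermediate B -> side product A; intermediate C -> side product B; starting material -> target; intermediate B <-> intermediate C; intermediate A -> target; starting material <-> dormant form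
- "hardly changes" means that all values lie within two and a half points (for a concentration: within two and a half percent of the largest)

Does the charge cost anything? At 15.0 min red leads green by 1.4 percentage points, more than the scatter of 0.5 points on each reading, so this is a rough reading. Among the proposed steps, starting material + intermediate A -> side product C has a rate that goes with the product of two concentrations. Dividing the gap by the difference in charge gives 0.0933 M⁻¹: the charge penalty, the yield, as a fraction of the charge, lost per molar of extra charge at a fixed time, here read at 15.0 min. We assume that it holds unchanged up to 20 min and out to 0.40 M.

What does red reach at 20 min? We replace the curve by its mean slope over each window. Red gains 7 points from 6.00 min to 10.0 min and 4.5 points from there to 15.0 min, so the mean slope falls to 0.514 of its value. Applying that factor once more gives 41.0%. Holding the slope unchanged instead adds 2.2 points to this estimate, and so to each of the yields we reckon from it.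

Does the charge beat the penalty? South-east holds 2.67 times the charge of west and, by our penalty, gives 2.3 points less yield, so in our reckoning the charge grows faster than the yield falls. We reckon 0.0612 M, 0.0997 M and 0.154 M, rising all the way.

The forecast gives 0.061 M, 0.1 M and 0.154 M, rises all the way, since “the charge grows much faster than the yield falls”.

The flasks give 0.0630 M, 0.101 M and 0.157 M: rises all the way.

    starting material ⇌ intermediate B (K = 15.0, k = 0.00120 s⁻¹)
    starting material + intermediate A → side product C (k = 0.0220 M⁻¹ s⁻¹)
    starting material → intermediate A (k = 5.30 × 10⁻⁴ s⁻¹)
    target → over-reaction product (k = 1.50 × 10⁻⁶ s⁻¹)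
    intermediate B → side product A (k = 0.00350 s⁻¹)
    intermediate C → side product B (k = 9.80 × 10⁻⁴ s⁻¹)
    starting material → target (k = 0.00140 s⁻¹)
    intermediate B ⇌ intermediate C (K = 0.160, k = 3.00 × 10⁻⁵ s⁻¹)
    intermediate A → target (k = 7.50 × 10⁻⁴ s⁻¹)
    starting material ⇌ dormant form (K = 0.880, k = 0.00110 s⁻¹)

Starting from the 42.0% of target in west, the charge penalty gives 41.1% for south-west and 39.7% for south-east, and those flasks hold 40.6% and 39.1%. Side product C stands at 7.85% in west and 14.3% in south-east. In west at 3.22 min, the selectivity of intermediate A favours side product C: its rate to target is less than its rate to side product C, by a ratio of 0.51.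

(The readings stem from a simulated flask on assumed constants, noise included.)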